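The rate constants are those of an exercise; the flask was simulated.

The flask holds ten times as much free monomer as initiator, so the charge offers 11.1 units per chain.

free monomer 2.0 mM; initiator 0.18 mM; time 8.0 s

    free monomer + initiator → living end + monomer in chains (k1 = 2800 M⁻¹ s⁻¹)
    free monomer + living end → monomer in chains + living end, rate k2*[living end]*[free monomer] (k2 = 270 M⁻¹ s⁻¹)
    living end → dead end (k3 = 0.034 s⁻¹)

- the average divides the monomer in chains by the number of chains begun, living and dead together
- run time (flask): 8.0 s

* average number of monomer units in a chain (chains begun, living or dead) at 8.0 s
* part of the free monomer that has reacted at 8.0 s

1. The puzzle: in this flask the initiator had a half-life of 0.124 s at the free monomer charge, and the half-life of a living end was longer than the run, 20 s against 8.0 s. That seemed to promise 11.1 units per chain, yet I reckoned 3.92.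

2. Initiator, charged in the smaller amount, is the limiting reagent. Each one gives one living end, and a dead end stays a chain, so the balance counts chains begun. The run covered 64.5 such initiator half-lives, so as an estimate I treated initiation as instant, counted 0.18 mM of chains begun, and started growth from 1.82 mM of free monomer.

3. Growth is pseudo-first-order in free monomer. I defined the growth exposure X as the time integral of the growth constant times the living end, which decays by the third step: 0.340. Free monomer falls by the factor e^(−X).

4. That left 1.29 mM, so I reckoned 3.92 units and 35.3 % reacted. With living end held at the initiator charge, free monomer has a half-life by growth of 14.3 s, longer than the run.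

The forecast said 3.87 and 34.8 %, a conversion below mine. Its grounds began: “Initiation is over within about a second”.

The simulation gave 3.87 and 34.8 %, so the forecast held.

In this flask at 3.51 s free monomer had a half-life of 16 s by growth, longer than the run. At 8.00 s this flask still held 65.2 % of its free monomer. X contains no free monomer charge, so I carried 0.340 to the neighbour charged with 5.0 mM: it gives 8.72 units and 31.4 % reacted. That neighbour computed 8.68 and 31.2 %.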